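## Retrosynthetic overview
1. The chlorohydrin ester comes from anti opening, by chloride at C3', of a (2S,3R)-2,3-dimethyloxirane-2-carboxylate. That ester comes from the core 3β-alcohol and an epoxy acid made by Sharpless epoxidation.
2. The tertiary 4α-acetate comes from kinetic hydrolysis of a 3,4-cyclic orthoacetate. The 3β-OH comes from α-face hydride delivery to a 4α-hydroxy-3-ketone.
3. The ring B enone, the C7–C11 bond and C5-H come from a deconjugative aldol of a C5=C6/C8-ketone dienolate with acetone, followed by reconjugation.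
4. The 4α-OH comes from hydroxylation of the extended dienolate of a bicyclic enedione. That enedione comes from a one-carbon ring expansion of a Hajos–Parrish-type hydrindenedione, in which the quaternary C10 shifts from the carbonyl carbon to the new C9.
5. Ring order: the five-membered ring is bought. Ring A is built by asymmetric annulation. Ring B is formed by expanding the five-membered ring to six.

Assumption: locants C1–C15 are eudesmane locants (C10 angular-methyl carbon, C5 ring-fusion CH, C8 enone carbonyl, C11 carbinol carbon, primes for the butanoate), β is the face of the angular methyl, and the target SMILES is read as 3β-acyloxy, 4α-acetoxy/4β-methyl, 5α-H, 10β-methyl, (2'R,3'S).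

## Route

Step 1
Reactants: 1 2-methylcyclopentane-1,3-dione; 2 pent-1-en-3-one (ethyl vinyl ketone)
Product: 3 2-methyl-2-(3-oxopentyl)cyclopentane-1,3-dione
Conditions: 2 (1.5 equiv), AcOH (cat.), H2O, 70 °C
Reagents that add atoms: none
Why: Michael addition of the acidic 1,3-dione to an unhindered vinyl ketone stops cleanly at the triketone, because the product has no C–H left between the ring carbonyls, and no stereocentre is formed.

Step 2
Reactants: 3 2-methyl-2-(3-oxopentyl)cyclopentane-1,3-dione
Product: 4 (7aS)-4,7a-dimethyl-2,3,7,7a-tetrahydro-1H-indene-1,5(6H)-dione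
Conditions: (S)-phenylalanine (1.0 equiv), (1S)-(+)-camphor-10-sulfonic acid (0.5 equiv), DMF, 30 → 70 °C; recrystallisation
Reagents that add atoms: none
Why: In this Hajos–Parrish–Eder–Sauer–Wiechert reaction the enamine of the side-chain ketone attacks one of the two enantiotopic ring carbonyls in a hydrogen-bonded transition state and the aldol dehydrates, so the (S)-amino acid gives the (7aS)-enedione and thereby fixes C10 (β-methyl).

Step 3
Reactants: 4 (7aS)-4,7a-dimethyl-2,3,7,7a-tetrahydro-1H-indene-1,5(6H)-dione; 5 dibromomethane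
Product: 11 (4aR)-1,4a-dimethyl-4,4a,7,8-tetrahydronaphthalene-2,6(3H,5H)-dione, via potassium dienolate 6 (not isolated), via dibromomethyllithium 7 (not isolated), via dibromomethyl carbinolate 8 (not isolated), via lithium bromocarbenoid 9 (not isolated), via ring-expanded bis-enolate 10 (not isolated)
Conditions: KH (1.05 equiv), THF, 0 °C; cannulate into 7 [5 (1.5 equiv) + LDA (1.5 equiv), THF, −95 °C]; n-BuLi (3.5 equiv), −95 → 0 °C; 2 M HCl, 0 °C → rt
Reagents that add atoms: none
Why: This is a Nozaki-type β-oxido carbenoid ring enlargement (a semipinacol-type 1,2-shift) in which KH masks the enone as its thermodynamic extended dienolate 6, so 7 adds only to the cyclopentanone (α face), Br/Li exchange gives 9, and the alkoxide pushes the better σ-donor, the quaternary allylic C10 that lies anti to the leaving bromide in the least crowded rotamer, onto the carbenoid carbon with retention at C10, which places the new CH2 (C9) between C10 and the carbonyl (now C8) before the acid work-up reconjugates ring A.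

Step 4
Reactants: 11 (4aR)-1,4a-dimethyl-4,4a,7,8-tetrahydronaphthalene-2,6(3H,5H)-dione
Product: 13 (1S,4aR)-1-hydroxy-1,4a-dimethyl-3,4,4a,5-tetrahydronaphthalene-2,6(1H,7H)-dione (4α-OH, C5=C6), via potassium dienolate 12 (not isolated)
Conditions: KHMDS (1.05 equiv), THF, −78 → −10 °C; 3-phenyl-2-(phenylsulfonyl)oxaziridine (1.05 equiv), −78 °C, 15 min; AcOH, −78 °C
Reagents that add atoms: 3-phenyl-2-(phenylsulfonyl)-1,2-oxaziridine, O=S(=O)(N1OC1c2ccccc2)c3ccccc3
Why: This is a Davis hydroxylation of a thermodynamic extended dienolate in which, as in the classical deconjugative α-alkylation of 4-substituted octalones, the electrophile enters at C4 and the alkene moves to C5=C6, the bulky oxaziridine comes from the α face because the 1,3-related angular methyl shields the β face (this sets 4S, 4α-OH/4β-Me), and the fast cold quench prevents proton relay from the acidic C7-H2 and hence over-oxidation.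

Step 5
Reactants: 13 (1S,4aR)-1-hydroxy-1,4a-dimethyl-3,4,4a,5-tetrahydronaphthalene-2,6(1H,7H)-dione; 14 acetone
Product: 19 (1S,4aR,8aR)-1-hydroxy-7-(2-hydroxypropan-2-yl)-1,4a-dimethyl-1,3,4,4a,5,8a-hexahydronaphthalene-2,6-dione, via dilithium alkoxide dienolate 15 (not isolated), via dilithium aldolate 16 (not isolated), via dilithium hydroxyalkyl dienolate 17 (not isolated), via deconjugated aldol 18 (not isolated)
Conditions: LiHMDS (2.15 equiv), THF, −78 °C; 14 (10 equiv), −78 → −25 °C, 3 h; AcOH (2.15 equiv), −78 °C; DBU (0.2 equiv), 0 °C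
Reagents that add atoms: none
Why: Proposed new method: a formal Morita–Baylis–Hillman hydroxyalkylation with a simple ketone run through a latent dienolate, in which the doubly activated C7-H of the β,γ-unsaturated ketone 13 is removed (C4 carries an alkoxide that cannot leave, so no vinylogous β-elimination), 15 attacks acetone at its open α-carbon C7 because the γ-carbon C5 is fully substituted, the uphill aldolate 16 is drained by a proton shift from the still acidic C7-H relayed by HN(SiMe3)2 to give the hydrogen-bonded dienolate 17 (this relay is what makes a ketone acceptor viable), acid gives 18, and catalytic DBU removes C7-H again and reprotonates kinetically at C5 from the α face (axial, anti to the 4β- and 10β-methyls) to give the conjugated, hydrogen-bonded enone with 5α-H that DBU no longer deprotonates, the closest known chemistry being the deconjugative α-aldol of extended dienolates with aldehydes followed by base reconjugation, which has not been shown with acetone or on such a ketone.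

Step 6
Reactants: 19 (1S,4aR,8aR)-1-hydroxy-7-(2-hydroxypropan-2-yl)-1,4a-dimethyl-1,3,4,4a,5,8a-hexahydronaphthalene-2,6-dione
Product: 20 (4aR,5S,6S,8aR)-5,6-dihydroxy-3-(2-hydroxypropan-2-yl)-5,8a-dimethyl-4a,5,6,7,8,8a-hexahydronaphthalen-2(1H)-one
Conditions: NaBH4 (0.6 equiv), MeOH/CH2Cl2 (1:1), −78 °C
Reagents that add atoms: none
Why: This is a chemoselective borohydride reduction in which the saturated, inductively activated α-hydroxy ketone at C3 reacts far faster than the hindered α-branched conjugated C8 ketone, and axial hydride delivery from the open α face (the β face carries the axial 4β- and 10β-methyls) gives the equatorial 3β-alcohol (3S).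

Step 7
Reactants: 20 (4aR,5S,6S,8aR)-5,6-dihydroxy-3-(2-hydroxypropan-2-yl)-5,8a-dimethyl-4a,5,6,7,8,8a-hexahydronaphthalen-2(1H)-one
Product: 22 (1S,2S,4aR,8aR)-2-hydroxy-7-(2-hydroxypropan-2-yl)-1,4a-dimethyl-6-oxo-1,2,3,4,4a,5,6,8a-octahydronaphthalen-1-yl acetate, via cyclic orthoacetate 21 (not isolated)
Conditions: MeC(OMe)3 (5 equiv), PPTS (5 mol %), CH2Cl2, rt; then AcOH/H2O (4:1), 0 °C
Reagents that add atoms: trimethyl orthoacetate, COC(C)(OC)OC; water, O
Why: This is the orthoester route to the ester of the more hindered hydroxyl, in which only the vicinal 3,4-diol can close the cyclic orthoacetate 21 (the lone C11-OH at most exchanges reversibly), and kinetic acid hydrolysis frees the less hindered secondary O3 and leaves the acetyl on the tertiary O4, as in the standard preparation of corticosteroid 17α-monoesters, without touching any stereocentre.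

Step 8
Reactants: 23 (E)-2-methylbut-2-en-1-ol
Product: 24 [(2R,3R)-2,3-dimethyloxiran-2-yl]methanol
Conditions: Ti(OiPr)4 (5 mol %), D-(−)-diisopropyl tartrate (6 mol %), t-BuOOH (2 equiv), 4 Å MS, CH2Cl2, −20 °C
Reagents that add atoms: tert-butyl hydroperoxide, CC(C)(C)OO
Why: In this Katsuki–Sharpless asymmetric epoxidation E-allylic alcohols give (2S,3S)-epoxy alcohols with L-(+)-tartrate, so D-(−)-tartrate gives (2R,3R), and syn oxygen transfer keeps CH2OH trans to the C3 methyl.

Step 9
Reactants: 24 [(2R,3R)-2,3-dimethyloxiran-2-yl]methanol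
Product: 25 (2S,3R)-2,3-dimethyloxirane-2-carboxylic acid
Conditions: RuCl3 (2 mol %), NaIO4 (3 equiv), MeCN/EtOAc/H2O, 0 °C
Reagents that add atoms: sodium periodate, [Na+].[O-]I(=O)(=O)=O
Why: Catalytic RuO4 oxidation (Sharpless conditions) takes primary epoxy alcohols to glycidic acids without opening the oxirane, and the C2 descriptor changes from R to S only through the priority change.

Step 10
Reactants: 22 (1S,2S,4aR,8aR)-2-hydroxy-7-(2-hydroxypropan-2-yl)-1,4a-dimethyl-6-oxo-1,2,3,4,4a,5,6,8a-octahydronaphthalen-1-yl acetate; 25 (2S,3R)-2,3-dimethyloxirane-2-carboxylic acid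
Product: 27 (1S,2S,4aR,8aR)-1-acetoxy-7-(2-hydroxypropan-2-yl)-1,4a-dimethyl-6-oxo-1,2,3,4,4a,5,6,8a-octahydronaphthalen-2-yl (2S,3R)-2,3-dimethyloxirane-2-carboxylate, via mixed anhydride 26 (not isolated)
Conditions: 25 (1.5 equiv), 2,4,6-Cl3C6H2COCl (1.5 equiv), Et3N (2 equiv), toluene, rt; then 22, DMAP (2 equiv), rt
Reagents that add atoms: none
Why: In this Yamaguchi esterification the oxirane ties back the α-substituents, so the quaternary acyl donor is small enough for the hindered equatorial 3β-OH, the tertiary C11-OH is inert at rt, the aprotic short reaction limits O4→O3 acetyl migration, and no stereocentre changes.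

Step 11
Reactants: 27 (1S,2S,4aR,8aR)-1-acetoxy-7-(2-hydroxypropan-2-yl)-1,4a-dimethyl-6-oxo-1,2,3,4,4a,5,6,8a-octahydronaphthalen-2-yl (2S,3R)-2,3-dimethyloxirane-2-carboxylate
Product: 28 (1S,2S,4aR,8aR)-1-acetoxy-7-(2-hydroxypropan-2-yl)-1,4a-dimethyl-6-oxo-1,2,3,4,4a,5,6,8a-octahydronaphthalen-2-yl (2R,3S)-3-chloro-2-hydroxy-2-methylbutanoate (target)
Conditions: HCl (1 M in Et2O, 1.5 equiv), CH2Cl2, −30 → 0 °C
Reagents that add atoms: hydrogen chloride, Cl
Why: In this acid-activated SN2 opening of a glycidic ester chloride attacks the secondary C3', which is remote from the electron-withdrawing ester and not quaternary, with inversion, while C2' keeps its geometry, so the (2S,3R)-epoxide gives the (2R,3S)-chlorohydrin.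

## Compound list
1 | 2-methylcyclopentane-1,3-dione | CC1C(=O)CCC1=O | starting material
2 | pent-1-en-3-one | CCC(=O)C=C | starting material
3 | 2-methyl-2-(3-oxopentyl)cyclopentane-1,3-dione | CCC(=O)CCC1(C)C(=O)CCC1=O | intermediate
4 | (7aS)-4,7a-dimethyl-2,3,7,7a-tetrahydro-1H-indene-1,5(6H)-dione | CC1=C2CCC(=O)[C@@]2(C)CCC1=O | intermediate
5 | dibromomethane | BrCBr | starting material
6 | potassium extended dienolate of 4 (O− on C3, C3=C4 and C5=C6, cyclopentanone free) | CC1=C([O-])CC[C@@]2(C)C1=CCC2=O.[K+] | intermediate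
7 | dibromomethyllithium | [Li]C(Br)Br | intermediate
8 | dibromomethyl carbinolate (CHBr2 α, O− β on the former ketone carbon, ring A still dienolate) | CC1=C([O-])CC[C@@]2(C)C1=CC[C@@]2([O-])C(Br)Br.[K+].[Li+] | intermediate
9 | lithium bromocarbenoid (CHBrLi in place of CHBr2 in 8) | CC1=C([O-])CC[C@@]2(C)C1=CC[C@@]2([O-])C([Li])Br.[K+].[Li+] | intermediate
10 | ring-expanded bis-enolate (C8(O−)=C9 enolate plus ring A dienolate) | CC1=C([O-])CC[C@@]2(C)C1=CCC([O-])=C2.[K+].[Li+] | intermediate
11 | (4aR)-1,4a-dimethyl-4,4a,7,8-tetrahydronaphthalene-2,6(3H,5H)-dione | CC1=C2CCC(=O)C[C@@]2(C)CCC1=O | intermediate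
12 | potassium extended dienolate of 11 | CC1=C([O-])CC[C@@]2(C)C1=CCC(=O)C2.[K+] | intermediate
13 | (1S,4aR)-1-hydroxy-1,4a-dimethyl-3,4,4a,5-tetrahydronaphthalene-2,6(1H,7H)-dione | O[C@]1(C)C(=O)CC[C@]2(C)CC(=O)CC=C21 | intermediate
14 | acetone | CC(C)=O | starting material
15 | dilithium C4-alkoxide / C8(O−)=C7–C6=C5 dienolate of 13 | [O-][C@]1(C)C(=O)CC[C@]2(C)CC([O-])=CC=C21.[Li+].[Li+] | intermediate
16 | dilithium aldolate (C7–C(CH3)2O−, C5=C6, C7 epimers) | [O-][C@]1(C)C(=O)CC[C@]2(C)CC(=O)C(C(C)(C)[O-])C=C21.[Li+].[Li+] | intermediate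
17 | dilithium C7-(2-hydroxypropan-2-yl) dienolate | [O-][C@]1(C)C(=O)CC[C@]2(C)CC([O-])=C(C(C)(C)O)C=C21.[Li+].[Li+] | intermediate
18 | deconjugated aldol (C5=C6, C7-H, C7 epimers) | O[C@]1(C)C(=O)CC[C@]2(C)CC(=O)C(C(C)(C)O)C=C21 | intermediate
19 | (1S,4aR,8aR)-1-hydroxy-7-(2-hydroxypropan-2-yl)-1,4a-dimethyl-1,3,4,4a,5,8a-hexahydronaphthalene-2,6-dione | O[C@]1(C)C(=O)CC[C@]2(C)CC(=O)C(C(C)(C)O)=C[C@H]21 | intermediate
20 | (4aR,5S,6S,8aR)-5,6-dihydroxy-3-(2-hydroxypropan-2-yl)-5,8a-dimethyl-4a,5,6,7,8,8a-hexahydronaphthalen-2(1H)-one | O[C@]1(C)[C@@H](O)CC[C@]2(C)CC(=O)C(C(C)(C)O)=C[C@H]21 | intermediate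
21 | 3,4-O-(1-methoxyethylidene) cyclic orthoacetate of 20 (orthoester carbon epimers) | COC1(C)O[C@]2(C)[C@@H](O1)CC[C@]3(C)CC(=O)C(C(C)(C)O)=C[C@H]32 | intermediate
22 | (1S,2S,4aR,8aR)-2-hydroxy-7-(2-hydroxypropan-2-yl)-1,4a-dimethyl-6-oxo-1,2,3,4,4a,5,6,8a-octahydronaphthalen-1-yl acetate | CC(=O)O[C@]1(C)[C@@H](O)CC[C@]2(C)CC(=O)C(C(C)(C)O)=C[C@H]21 | intermediate
23 | (E)-2-methylbut-2-en-1-ol | C/C=C(\C)CO | starting material
24 | [(2R,3R)-2,3-dimethyloxiran-2-yl]methanol | C[C@H]1O[C@]1(C)CO | intermediate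
25 | (2S,3R)-2,3-dimethyloxirane-2-carboxylic acid | C[C@H]1O[C@]1(C)C(=O)O | intermediate
26 | (2S,3R)-2,3-dimethyloxirane-2-carboxylic 2,4,6-trichlorobenzoic anhydride | C[C@H]1O[C@]1(C)C(=O)OC(=O)c2c(Cl)cc(Cl)cc2Cl | intermediate
27 | 3β-[(2S,3R)-2,3-dimethyloxirane-2-carbonyloxy] 4α-acetate (name as in step 10) | CC(=O)O[C@]1(C)[C@@H](OC(=O)[C@@]3(C)O[C@@H]3C)CC[C@]2(C)CC(=O)C(C(C)(C)O)=C[C@H]21 | intermediate
28 | CNP0119872.1 (name as in step 11) | CC(=O)O[C@]1(C)[C@@H](OC(=O)[C@@](C)(O)[C@H](C)Cl)CC[C@]2(C)CC(=O)C(C(C)(C)O)=C[C@H]21 | target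

## Step count and risks
- Total steps: 11.
- Longest linear sequence: 9 (steps 1–7, 10, 11).

Risk 1, step 3 (ring expansion).
- What can fail: incomplete masking of the enone, enolisation instead of addition, or migration of C7 instead of C10.
- Fallback, from 4 back to 11: addition and rearrangement are separated, and the anionic carbenoid is replaced by a cationoid leaving group.
- Compound 4, masked as 6, is treated with PhSeCH2Li (from (PhSe)2CH2 and n-BuLi, THF, −78 °C). Dilute acid work-up gives the β-hydroxy selenide (1S,7aS)-1-hydroxy-4,7a-dimethyl-1-[(phenylselanyl)methyl]-1,2,3,6,7,7a-hexahydro-5H-inden-5-one F1, which is purified.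
- m-CPBA (3 equiv) with K2HPO4 in CH2Cl2/MeOH oxidises selenium to the selenone (1S,7aS)-1-hydroxy-4,7a-dimethyl-1-[(phenylselenonyl)methyl]-1,2,3,6,7,7a-hexahydro-5H-inden-5-one F2.
- The selenonyl group of F2 leaves in a semipinacol 1,2-shift. In this reaction class the more substituted carbon is the known migrating group. The electron-poor enone is inert to the peracid, and the product is 11.

Risk 2, step 5 (proposed new step).
- What can fail: the acetone aldol may stay on the starting side, 18 may undergo retro-aldol under DBU, or C5 may be protonated on the wrong face.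
- Fallback with known chemistry, from 11 back to 19 (it also bypasses step 4).
- Reductive α-hydroxylation of the enone (Mn(dpm)3 cat., PhSiH3, O2, i-PrOH, then P(OEt)3) delivers H to C5 and O to C4, both from the α face. The product is (1S,4aR,8aR)-1-hydroxy-1,4a-dimethyloctahydronaphthalene-2,6-dione F3.
- LDA (2.2 equiv), ZnCl2 and acetone at −78 °C give the C7 aldol (1S,4aR,8aR)-1-hydroxy-7-(2-hydroxypropan-2-yl)-1,4a-dimethyloctahydronaphthalene-2,6-dione F4.
- Catalytic p-TsOH in warm toluene dehydrates F4 to the isopropylidene ketone (1S,4aR,8aR)-1-hydroxy-1,4a-dimethyl-7-(propan-2-ylidene)octahydronaphthalene-2,6-dione F5.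
- Dye-sensitised photooxygenation (O2, tetraphenylporphyrin, hν, CH2Cl2, 0 °C) is a Schenck ene reaction that abstracts hydrogen from the ring CH2 geminal to the carbonyl. It gives the hydroperoxide (1S,4aR,8aR)-7-(2-hydroperoxypropan-2-yl)-1-hydroxy-1,4a-dimethyl-1,3,4,4a,5,8a-hexahydronaphthalene-2,6-dione F6. PPh3 reduces F6 to 19.

Risk 3, step 11 (final opening).
- What can fail: HCl may ionise or dehydrate the tertiary C11-OH, or trigger loss of the 4-acetate.
- Fallback, from 25 and 22 back to 28: the order is inverted so that acid never meets the core.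
- Compound 25 is opened with HCl (1 M in Et2O, 0 °C) to (2R,3S)-3-chloro-2-hydroxy-2-methylbutanoic acid F7.
- F7 has an unreactive tertiary hydroxyl and needs no protection. It is coupled directly with 22 by Shiina esterification (2-methyl-6-nitrobenzoic anhydride, DMAP, CH2Cl2, rt) to give 28.

## Further compounds
F1 | step 3 | (1S,7aS)-1-hydroxy-4,7a-dimethyl-1-[(phenylselanyl)methyl]-1,2,3,6,7,7a-hexahydro-5H-inden-5-one | CC1=C2CC[C@@](O)(C[Se]c3ccccc3)[C@@]2(C)CCC1=O
F2 | step 3 | (1S,7aS)-1-hydroxy-4,7a-dimethyl-1-[(phenylselenonyl)methyl]-1,2,3,6,7,7a-hexahydro-5H-inden-5-one | CC1=C2CC[C@@](O)(C[Se](=O)(=O)c3ccccc3)[C@@]2(C)CCC1=O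
F3 | step 5 | (1S,4aR,8aR)-1-hydroxy-1,4a-dimethyloctahydronaphthalene-2,6-dione | O[C@]1(C)C(=O)CC[C@]2(C)CC(=O)CC[C@H]21
F4 | step 5 | (1S,4aR,8aR)-1-hydroxy-7-(2-hydroxypropan-2-yl)-1,4a-dimethyloctahydronaphthalene-2,6-dione (C7 epimers) | O[C@]1(C)C(=O)CC[C@]2(C)CC(=O)C(C(C)(C)O)C[C@H]21
F5 | step 5 | (1S,4aR,8aR)-1-hydroxy-1,4a-dimethyl-7-(propan-2-ylidene)octahydronaphthalene-2,6-dione | O[C@]1(C)C(=O)CC[C@]2(C)CC(=O)C(=C(C)C)C[C@H]21
F6 | step 5 | (1S,4aR,8aR)-7-(2-hydroperoxypropan-2-yl)-1-hydroxy-1,4a-dimethyl-1,3,4,4a,5,8a-hexahydronaphthalene-2,6-dione | O[C@]1(C)C(=O)CC[C@]2(C)CC(=O)C(C(C)(C)OO)=C[C@H]21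
F7 | step 11 | (2R,3S)-3-chloro-2-hydroxy-2-methylbutanoic acid | OC(=O)[C@@](C)(O)[C@H](C)Cl
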